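**Retrosynthetic overview**

1. Target 24 ⇐ saponification, diimide reduction, Wittig olefination (C3 arm) and cross-metathesis (C6 arm) from the core 15, (3R,6R)-3-(hydroxymethyl)-6-allyl-3,6-dimethyl-1,2-dioxane.
2. 15 ⇐ resolution (camphanate) of rac-12 ⇐ anti allylation of the bridged peroxyketal 10 (1,4-dimethyl-2,3,5-trioxabicyclo[2.2.2]octane). Its CH2–O bridge is not in the target: it relays configuration across the ring and is cleaved in that step.
3. 10 ⇐ insertion of O2 into the C1–C2 bond of cyclobutanediol 7 (cyclobutane → 1,2-dioxane, 4 → 6), then cage ketalization. Enabling feature: a strained four-membered ring in which C1 is a tertiary carbinol (alkoxy-radical site, later the ketal carbon) and C2 is fully substituted (Me, CH2OH), so that C2 becomes the tertiary radical that takes up O2 and carries the OH that closes the cage.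
4. 7 ⇐ MeMgBr + cyclobutanone 6 ⇐ epoxidation/semipinacol ring expansion (3 → 4) of 1-isopropenylcyclopropanol 4 ⇐ cyclopropanone hemiketal 1 + Grignard reagent 2.
5. Ring order: cyclopropane → cyclobutane → 1,2-dioxane (formed inside the temporary cage) → cage opened.

Key step: step 4

Remark on the chemistry: the carbon radical that takes up O2 in step 4 is planar, so 10 forms as a racemate. The absolute configuration is therefore taken from a separation of diastereomeric camphanates (steps 6 and 7), the first point at which a handle exists.

**Route**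

Step 1
Reactants: 1 1-ethoxycyclopropan-1-ol (cyclopropanone ethyl hemiketal); 2 isopropenylmagnesium bromide
Product: 4 1-(prop-1-en-2-yl)cyclopropan-1-ol, via cyclopropanone 3 (not isolated)
Conditions: 2 (2.5 equiv), THF, 0 °C to reflux; aq. NH4Cl
Reagents that add atoms: none
Why: Grignard addition to a cyclopropanone hemiketal: the first equivalent of 2 deprotonates 1, the magnesium hemiketal releases cyclopropanone in the flask, and the second equivalent adds to its strained C=O.

Step 2
Reactants: 4 1-(prop-1-en-2-yl)cyclopropan-1-ol
Product: 6 rac-2-(hydroxymethyl)-2-methylcyclobutan-1-one, via cyclopropanol epoxide 5 (not isolated)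
Conditions: mCPBA (1.0 equiv), CH2Cl2, 0 °C to rt
Reagents that add atoms: meta-chloroperoxybenzoic acid, O=C(OO)c1cccc(Cl)c1
Why: Prilezhaev epoxidation of the 1,1-disubstituted alkene, then acid-promoted semipinacol ring expansion of the 1-(oxiranyl)cyclopropanol (a cyclopropane C–C bond migrates to the tertiary epoxide carbon), which places Me and CH2OH on the carbon next to the new carbonyl; the stereocentre forms racemic and is remade in step 4.

Step 3
Reactants: 6 rac-2-(hydroxymethyl)-2-methylcyclobutan-1-one
Product: 7 2-(hydroxymethyl)-1,2-dimethylcyclobutan-1-ol (racemic; both diastereomers)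
Conditions: MeMgBr (3 equiv), THF, −78 °C to 0 °C; aq. NH4Cl
Reagents that add atoms: methylmagnesium bromide, C[Mg]Br
Why: Grignard 1,2-addition to the strained ketone after deprotonation of the hydroxyl; the diastereomer ratio does not matter because the carbinol carbon becomes a carbonyl carbon in step 4.

Step 4
Reactants: 7 2-(hydroxymethyl)-1,2-dimethylcyclobutan-1-ol
Product: 10 rac-(1R,4S)-1,4-dimethyl-2,3,5-trioxabicyclo[2.2.2]octane, via keto hydroperoxide 8 (not isolated), via dioxanol 9 (not isolated)
Conditions: Co(acac)2 (10 mol %), O2 (1 atm), MeCN, 40 °C; then CSA (10 mol %), 4 Å MS, CH2Cl2, rt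
Reagents that add atoms: dioxygen, O=O
Why: Co(II)/O2 generates the cobalt-bound alkoxy radical of the strained tertiary cyclobutanol, β-scission of the C1–C2 ring bond gives the tertiary radical at C2, O2 traps it, and the resulting hydroperoxide 8 adds to the new ketone, so that O2 is inserted into the four-membered ring and the 1,2-dioxane appears by a 4 → 6 ring expansion. The closest known reaction type is the cobalt- or manganese-catalysed aerobic ring expansion of tertiary cyclobutanols to 1,2-dioxan-3-ols (and of cyclopropanols to 1,2-dioxolan-3-ols). The dioxane closes by 6-exo-trig addition of the OOH oxygen to the C=O, and acid then closes the CH2–O bridge by addition of the primary OH to the ionized hemiketal carbon (6-exo-trig with respect to the new oxane ring), which creates the oxane and 1,2,4-trioxane rings of the cage at once. The quaternary C–OO centre arises from a planar radical and is racemic, while the ketal centre is locked to it by the bicycle, so only one diastereomer can form and both diastereomers of 7 converge. The step needs β-scission toward C2 rather than C4 or CH3, which the full substitution of C2 and the ring strain secure, and it needs capture of the tertiary hydroperoxide before cobalt decomposes it, which the fast intramolecular hemiketalization and the storage of the O–O unit as a dialkyl peroxide in the cage should secure.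

Step 5
Reactants: 10 rac-(1R,4S)-1,4-dimethyl-2,3,5-trioxabicyclo[2.2.2]octane; 11 allyltrimethylsilane
Product: 12 rac-[(3R,6R)-3,6-dimethyl-6-(prop-2-en-1-yl)-1,2-dioxan-3-yl]methanol
Conditions: 11 (3 equiv), SnCl4 (1.1 equiv), CH2Cl2, −78 °C; aq. NaHCO3
Reagents that add atoms: none
Why: Hosomi–Sakurai allylation of a peroxyketal through its peroxycarbenium ion: SnCl4 binds the bridging ether oxygen (the most basic one), the C4–O5 bond of the cage ionizes, the stannate alkoxide on the CH2 arm stays ion-paired over the face it left (pseudo-axial), and the allylsilane adds axially to the opposite face, so that allyl ends trans to CH2OH and cis to the other methyl (3,6-trans-dimethyl), the new centre being controlled by the existing quaternary centre through the opened bridge.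

Step 6
Reactants: 12 rac-[(3R,6R)-3,6-dimethyl-6-(prop-2-en-1-yl)-1,2-dioxan-3-yl]methanol; 13 (1S)-(−)-camphanic chloride
Product: 14 [(3R,6R)-3,6-dimethyl-6-(prop-2-en-1-yl)-1,2-dioxan-3-yl]methyl (1S,4R)-4,7,7-trimethyl-3-oxo-2-oxabicyclo[2.2.1]heptane-1-carboxylate
Conditions: 13 (1.1 equiv), Et3N, DMAP (cat.), CH2Cl2, 0 °C to rt; separation of the two diastereomeric esters by chromatography and crystallization
Reagents that add atoms: none
Why: Acylation of the primary alcohol with an enantiopure acid chloride turns the racemate into two diastereomeric camphanates (classical resolution), of which the (3R,6R) ester is taken on, its configuration to be confirmed by X-ray analysis of the crystalline ester.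

Step 7
Reactants: 14 the (3R,6R) camphanate
Product: 15 [(3R,6R)-3,6-dimethyl-6-(prop-2-en-1-yl)-1,2-dioxan-3-yl]methanol
Conditions: K2CO3 (cat.), MeOH, rt to 40 °C
Reagents that add atoms: none
Why: Base-catalysed transesterification (methanolysis) releases the alcohol; the dialkyl peroxide has no hydrogen on its O-bearing carbons, so the base-induced Kornblum–DeLaMare cleavage is not possible.

Step 8
Reactants: 16 (4-bromobutyl)benzene; 17 allylmagnesium bromide
Product: 18 7-phenylhept-1-ene
Conditions: 17 (1.5 equiv), Li2CuCl4 (3 mol %), THF, 0 °C to rt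
Reagents that add atoms: none
Why: Copper-catalysed (Kochi) sp3–sp3 cross-coupling of a primary alkyl bromide with an allyl Grignard reagent gives the chain with the terminal alkene needed for metathesis.

Step 9
Reactants: 15 [(3R,6R)-3,6-dimethyl-6-(prop-2-en-1-yl)-1,2-dioxan-3-yl]methanol; 18 7-phenylhept-1-ene
Product: 19 [(3R,6R)-3,6-dimethyl-6-[(2E)-8-phenyloct-2-en-1-yl]-1,2-dioxan-3-yl]methanol (E/Z mixture; E isomer drawn)
Conditions: Grubbs second-generation catalyst (5 mol %), 18 (3 equiv), CH2Cl2, 40 °C
Reagents that add atoms: none
Why: Olefin cross-metathesis of two terminal alkenes with loss of ethene; a dialkyl peroxide and a free alcohol should be tolerated by the ruthenium carbene, and the alkene geometry is irrelevant because the double bond is reduced in step 12.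

Step 10
Reactants: 19 [(3R,6R)-3,6-dimethyl-6-[(2E)-8-phenyloct-2-en-1-yl]-1,2-dioxan-3-yl]methanol
Product: 20 (3R,6R)-3,6-dimethyl-6-[(2E)-8-phenyloct-2-en-1-yl]-1,2-dioxane-3-carbaldehyde
Conditions: Dess–Martin periodinane (1.3 equiv), CH2Cl2, 0 °C to rt
Reagents that add atoms: none
Why: Dess–Martin oxidation of the neopentyl-type primary alcohol; the aldehyde has no α-hydrogen, so it can neither epimerize nor eliminate the peroxide.

Step 11
Reactants: 20 (3R,6R)-3,6-dimethyl-6-[(2E)-8-phenyloct-2-en-1-yl]-1,2-dioxane-3-carbaldehyde; 21 methyl (triphenylphosphoranylidene)acetate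
Product: 22 methyl (2E)-3-[(3R,6R)-3,6-dimethyl-6-[(2E)-8-phenyloct-2-en-1-yl]-1,2-dioxan-3-yl]prop-2-enoate
Conditions: 21 (1.5 equiv), CH2Cl2, rt to 40 °C
Reagents that add atoms: none
Why: Wittig olefination with a stabilized ylide (E-selective) adds the two remaining carbons of the propanoate chain without touching the peroxide.

Step 12
Reactants: 22 methyl (2E)-3-[(3R,6R)-3,6-dimethyl-6-[(2E)-8-phenyloct-2-en-1-yl]-1,2-dioxan-3-yl]prop-2-enoate
Product: 23 methyl 3-[(3R,6S)-3,6-dimethyl-6-(8-phenyloctyl)-1,2-dioxan-3-yl]propanoate
Conditions: dipotassium azodicarboxylate (excess, in portions), AcOH, MeOH/CH2Cl2, 0 °C to rt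
Reagents that add atoms: none
Why: Diimide reduction (concerted syn transfer of two hydrogens) saturates both C=C bonds and, unlike catalytic hydrogenation, leaves the O–O bond intact; the descriptor at the phenyloctyl-bearing carbon changes from R to S only because the CIP priorities change.

Step 13
Reactants: 23 methyl 3-[(3R,6S)-3,6-dimethyl-6-(8-phenyloctyl)-1,2-dioxan-3-yl]propanoate
Product: 24 3-[(3R,6S)-3,6-dimethyl-6-(8-phenyloctyl)-1,2-dioxan-3-yl]propanoic acid
Conditions: LiOH (3 equiv), THF/H2O 3:1, rt; then aq. HCl to pH 3
Reagents that add atoms: lithium hydroxide, [Li+].[OH-]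
Why: Saponification of the methyl ester; the peroxide is γ to the carbonyl and sits on fully substituted carbons, so neither retro-Michael cleavage nor base-induced fragmentation can occur.

**Compound list**

1 | 1-ethoxycyclopropan-1-ol | CCOC1(O)CC1 | starting material
2 | isopropenylmagnesium bromide | CC(=C)[Mg]Br | starting material
3 | cyclopropanone (not isolated) | O=C1CC1 | intermediate
4 | 1-(prop-1-en-2-yl)cyclopropan-1-ol | CC(=C)C1(O)CC1 | intermediate
5 | 1-(2-methyloxiran-2-yl)cyclopropan-1-ol (racemic, not isolated) | CC1(CO1)C1(O)CC1 | intermediate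
6 | rac-2-(hydroxymethyl)-2-methylcyclobutan-1-one | CC1(CO)CCC1=O | intermediate
7 | 2-(hydroxymethyl)-1,2-dimethylcyclobutan-1-ol (racemic, both diastereomers) | CC1(O)CCC1(C)CO | intermediate
8 | 5-hydroperoxy-6-hydroxy-5-methylhexan-2-one (racemic, not isolated) | CC(=O)CCC(C)(CO)OO | intermediate
9 | 6-(hydroxymethyl)-3,6-dimethyl-1,2-dioxan-3-ol (racemic, not isolated) | CC1(O)CCC(C)(CO)OO1 | intermediate
10 | rac-(1R,4S)-1,4-dimethyl-2,3,5-trioxabicyclo[2.2.2]octane (racemate, one enantiomer drawn) | C1O[C@]2(C)CC[C@@]1(C)OO2 | intermediate
11 | allyltrimethylsilane | C=CC[Si](C)(C)C | starting material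
12 | rac-[(3R,6R)-3,6-dimethyl-6-(prop-2-en-1-yl)-1,2-dioxan-3-yl]methanol (racemate, one enantiomer drawn) | C[C@]1(CC=C)CC[C@](C)(CO)OO1 | intermediate
13 | (1S)-(−)-camphanic chloride | ClC(=O)[C@@]12CC[C@@](C)(C(=O)O1)C2(C)C | starting material
14 | [(3R,6R)-3,6-dimethyl-6-(prop-2-en-1-yl)-1,2-dioxan-3-yl]methyl (1S,4R)-4,7,7-trimethyl-3-oxo-2-oxabicyclo[2.2.1]heptane-1-carboxylate | C[C@]1(CC=C)CC[C@](C)(COC(=O)[C@@]23CC[C@@](C)(C(=O)O2)C3(C)C)OO1 | intermediate
15 | [(3R,6R)-3,6-dimethyl-6-(prop-2-en-1-yl)-1,2-dioxan-3-yl]methanol | C[C@]1(CC=C)CC[C@](C)(CO)OO1 | intermediate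
16 | (4-bromobutyl)benzene | BrCCCCc1ccccc1 | starting material
17 | allylmagnesium bromide | C=CC[Mg]Br | starting material
18 | 7-phenylhept-1-ene | C=CCCCCCc1ccccc1 | intermediate
19 | [(3R,6R)-3,6-dimethyl-6-[(2E)-8-phenyloct-2-en-1-yl]-1,2-dioxan-3-yl]methanol (E/Z mixture, E drawn) | C[C@]1(C/C=C/CCCCCc2ccccc2)CC[C@](C)(CO)OO1 | intermediate
20 | (3R,6R)-3,6-dimethyl-6-[(2E)-8-phenyloct-2-en-1-yl]-1,2-dioxane-3-carbaldehyde | C[C@]1(C/C=C/CCCCCc2ccccc2)CC[C@](C)(C=O)OO1 | intermediate
21 | methyl (triphenylphosphoranylidene)acetate | COC(=O)C=P(c1ccccc1)(c1ccccc1)c1ccccc1 | starting material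
22 | methyl (2E)-3-[(3R,6R)-3,6-dimethyl-6-[(2E)-8-phenyloct-2-en-1-yl]-1,2-dioxan-3-yl]prop-2-enoate | C[C@]1(C/C=C/CCCCCc2ccccc2)CC[C@](C)(/C=C/C(=O)OC)OO1 | intermediate
23 | methyl 3-[(3R,6S)-3,6-dimethyl-6-(8-phenyloctyl)-1,2-dioxan-3-yl]propanoate | C[C@]1(CCCCCCCCc2ccccc2)CC[C@](C)(CCC(=O)OC)OO1 | intermediate
24 | 3-[(3R,6S)-3,6-dimethyl-6-(8-phenyloctyl)-1,2-dioxan-3-yl]propanoic acid | C[C@]1(CCCCCCCCc2ccccc2)CC[C@](C)(CCC(=O)O)OO1 | target

**Step count and risks**

Total step count: 13. Longest linear sequence: 12 (steps 1–7 and 9–13; step 8 is a side branch).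

The three steps most likely to fail:

1. Step 5. What may go wrong: ionization of the peroxide C–O bond instead of the ether C–O bond of the cage (loss of the O–O unit), or attack of the allylsilane on the tether face (poor facial selectivity). The fallback avoids the peroxycarbenium ion altogether. It sets out from 9, obtained by leaving out the acid treatment of step 4, and comes back at 12. Trimethyl phosphonoacetate with LiCl and DBU in MeCN would olefinate the open keto hydroperoxide form (Horner–Wadsworth–Emmons) to methyl (2E)-6-hydroperoxy-7-hydroxy-3,6-dimethylhept-2-enoate F3. Under the same basic conditions its hydroperoxide should add to the enoate (intramolecular peroxy-Michael addition, 6-exo-trig) to give methyl 2-[rac-(3R,6R)-6-(hydroxymethyl)-3,6-dimethyl-1,2-dioxan-3-yl]acetate F4 together with its C3 epimer. Because this conjugate addition is reversible with base, the unwanted epimer would be separated and resubjected, so that selectivity becomes a matter of equilibration and recycling, not of a kinetic facial preference. DIBAL-H at −78 °C would reduce F4 to 2-[rac-(3R,6R)-6-(hydroxymethyl)-3,6-dimethyl-1,2-dioxan-3-yl]acetaldehyde F5, and Wittig methylenation with Ph3P=CH2 would give 12.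

2. Step 4. What may go wrong: cobalt-induced homolysis of the tertiary hydroperoxide before it cyclizes (with loss of the CH2OH arm as formaldehyde), or stalling of the radical chain by chelation of cobalt by the 1,3-diol. The fallback separates ring opening from peroxidation and brings in the peroxide by an ionic route without a metal. It sets out from 7 and comes back at 10. A manganese- or silver-mediated radical ring-opening bromination of the cyclobutanol with NBS would give 5-bromo-6-hydroxy-5-methylhexan-2-one F1. K2CO3 would close the bromohydrin to 4-(2-methyloxiran-2-yl)butan-2-one F2. Acid-catalysed perhydrolysis (ethereal H2O2, phosphomolybdic acid cat.) should open the epoxide at its tertiary carbon, and the hydroxy hydroperoxide 8 would close via 9 to 10 on treatment with CSA and molecular sieves.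

3. Step 6. What may go wrong: incomplete separation of the two camphanates (co-elution or co-crystallization), because the stereocentres of the dioxane are remote from those of the auxiliary. The fallback replaces the diastereomer separation by an enzymatic kinetic resolution. It sets out from 12 and comes back at 15. A lipase (for example Burkholderia cepacia lipase) with vinyl acetate in MTBE, chosen by screening so that the (3S,6S)-alcohol is the faster-reacting enantiomer, would remove that enantiomer as [(3S,6S)-3,6-dimethyl-6-(prop-2-en-1-yl)-1,2-dioxan-3-yl]methyl acetate F6. The unreacted alcohol 15 would be collected beyond half conversion; steps 6 and 7 are then not needed.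

**Further compounds**

F1 | step 4 | 5-bromo-6-hydroxy-5-methylhexan-2-one (racemic) | CC(=O)CCC(C)(Br)CO
F2 | step 4 | 4-(2-methyloxiran-2-yl)butan-2-one (racemic) | CC(=O)CCC1(C)CO1
F3 | step 5 | methyl (2E)-6-hydroperoxy-7-hydroxy-3,6-dimethylhept-2-enoate (racemic) | COC(=O)/C=C(\C)CCC(C)(CO)OO
F4 | step 5 | methyl 2-[rac-(3R,6R)-6-(hydroxymethyl)-3,6-dimethyl-1,2-dioxan-3-yl]acetate | C[C@]1(CC(=O)OC)CC[C@](C)(CO)OO1
F5 | step 5 | 2-[rac-(3R,6R)-6-(hydroxymethyl)-3,6-dimethyl-1,2-dioxan-3-yl]acetaldehyde | C[C@]1(CC=O)CC[C@](C)(CO)OO1
F6 | step 6 | [(3S,6S)-3,6-dimethyl-6-(prop-2-en-1-yl)-1,2-dioxan-3-yl]methyl acetate | C[C@@]1(CC=C)CC[C@@](C)(COC(C)=O)OO1
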